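**Retrosynthetic overview**

- Maackiaflavanone B is traced back, through its 7-O-MOM ether, to an isomeric (2S)-flavanone with only three rings. In this isomer two of the three C5 units still sit on oxygen: a prenyl group on O5 (ring A) and a 1,1-dimethylpropargyl group on O4' (ring B).
- Enabling feature: in ring A, C8 is para to O5 and the ortho carbon C4a is blocked. In ring B, the ring D atoms O4'-CMe2-CH=CH-C5' are those of an O4' 1,1-dimethylpropargyl ether folded onto C5', the only free carbon ortho to O4' because C3' bears the prenyl group. One heating therefore moves both units from O to C and closes ring D.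
- The bis-ether flavanone comes from a chalcone by oxa-Michael closure of ring C, followed by kinetic resolution at C2. The chalcone comes from a Claisen-Schmidt union of a phloroacetophenone ether with a 4-hydroxybenzaldehyde ether.
- Ring order: rings A and B are bought as arenes, ring C is closed in step 6, and ring D is closed last in step 8.

Key step: step 8

Remark: flavanone numbering is used throughout (O1, C2, C3, C4, C4a, C5 to C8, C8a for rings C and A; C1' to C6' for ring B; the pyran ring is ring D). Prenyl = 3-methylbut-2-enyl, MOM = methoxymethyl.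

Step 1
Reactants: 1 2,4,6-trihydroxyacetophenone
Product: 2 2,6-dihydroxy-4-(methoxymethoxy)acetophenone
Conditions: MOMCl (1.0 equiv), i-Pr2NEt, THF, 0 °C
Reagents that add atoms: chloromethyl methyl ether (MOMCl), COCCl
Why: Williamson-type O-alkylation in which the 4-OH, the most acidic hydroxyl and the only one not held in a hydrogen bond to the acetyl group, should take the single equivalent of MOMCl first.

Step 2
Reactants: 2 2,6-dihydroxy-4-(methoxymethoxy)acetophenone
Product: 3 2-hydroxy-4-(methoxymethoxy)-6-(prenyloxy)acetophenone
Conditions: prenyl bromide (1.05 equiv), K2CO3, acetone, reflux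
Reagents that add atoms: prenyl bromide, CC(C)=CCBr
Why: Williamson ether synthesis that should stop at the monoether, because once one of the two equivalent ortho hydroxyls is alkylated the other is locked in a strong chelate with the carbonyl group, and K2CO3 in acetone favours O- over C-alkylation.

Step 3
Reactants: 4 4-hydroxybenzaldehyde
Product: 5 4-hydroxy-3-prenylbenzaldehyde
Conditions: prenyl bromide, KOH, H2O, rt
Reagents that add atoms: prenyl bromide, CC(C)=CCBr
Why: Direct ortho C-prenylation of a phenoxide in water, where solvation of the phenoxide oxygen diverts the alkylation to the ortho carbon (para is blocked by the formyl group), and O-alkylated or doubly alkylated material is removed by chromatography.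

Step 4
Reactants: 5 4-hydroxy-3-prenylbenzaldehyde
Product: 6 3-prenyl-4-(2-methylbut-3-yn-2-yloxy)benzaldehyde
Conditions: 3-chloro-3-methylbut-1-yne, DBU, CuCl2·2H2O (1 mol %), MeCN, 0 °C to rt
Reagents that add atoms: 3-chloro-3-methylbut-1-yne, CC(C)(Cl)C#C
Why: Copper-catalysed O-propargylation of a phenol with a tertiary propargylic chloride, the standard entry to aryl 1,1-dimethylpropargyl ethers, which suits acceptor-substituted phenols such as 5 and runs far below the onset of the Claisen rearrangement.

Step 5
Reactants: 3 2-hydroxy-4-(methoxymethoxy)-6-(prenyloxy)acetophenone; 6 3-prenyl-4-(2-methylbut-3-yn-2-yloxy)benzaldehyde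
Product: 7 (E)-2'-hydroxy-4'-(methoxymethoxy)-6'-(prenyloxy)-3-prenyl-4-(2-methylbut-3-yn-2-yloxy)chalcone
Conditions: KOH (aq), EtOH, rt
Reagents that add atoms: none
Why: Claisen-Schmidt condensation (aldol addition and E1cB dehydration) that should give the E-enone, with the MOM acetal, both ethers, the alkenes and the alkyne all inert to hydroxide at room temperature.

Step 6
Reactants: 7 (E)-2'-hydroxy-4'-(methoxymethoxy)-6'-(prenyloxy)-3-prenyl-4-(2-methylbut-3-yn-2-yloxy)chalcone
Product: 8 (±)-7-(methoxymethoxy)-5-(prenyloxy)-2-[3-prenyl-4-(2-methylbut-3-yn-2-yloxy)phenyl]chroman-4-one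
Conditions: NaOAc, EtOH, reflux
Reagents that add atoms: none
Why: Intramolecular oxa-Michael addition (6-endo-trig chalcone-flavanone isomerisation) whose equilibrium should lie on the flavanone side because the 6'-alkoxy group twists the chalcone carbonyl out of conjugation, and C2 is formed racemic here and resolved in step 7.

Step 7
Reactants: 8 (±)-7-(methoxymethoxy)-5-(prenyloxy)-2-[3-prenyl-4-(2-methylbut-3-yn-2-yloxy)phenyl]chroman-4-one
Product: 9 (2S)-7-(methoxymethoxy)-5-(prenyloxy)-2-[3-prenyl-4-(2-methylbut-3-yn-2-yloxy)phenyl]chroman-4-one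
Conditions: Cp*RhCl[(R,R)-TsDPEN] (1 mol %), HCO2H/Et3N 5:2, EtOAc, rt, stopped just past half conversion
Reagents that add atoms: none
Why: Kinetic resolution by Noyori-Ikariya asymmetric transfer hydrogenation, a reaction type known for racemic flavanones, in which the (R,R)-catalyst builds a (4R)-alcohol and this is matched with the ring's preference for the 2,4-cis alcohol only in the (2R)-ketone, so the (2R)-ketone should be consumed and the (2S)-ketone 9 left for separation by chromatography.

Step 8
Reactants: 9 (2S)-7-(methoxymethoxy)-5-(prenyloxy)-2-[3-prenyl-4-(2-methylbut-3-yn-2-yloxy)phenyl]chroman-4-one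
Product: 14 (2S)-7-O-(methoxymethyl)maackiaflavanone B, via C6 dienone 10 (not isolated), via 8-prenyl phenol 11 (not isolated), via allenylphenol 12 (not isolated), via o-quinone methide 13 (not isolated)
Conditions: Eu(fod)3 (10 mol %), degassed o-xylene, Ar, sealed tube, 60 °C then 140 °C
Reagents that add atoms: none
Why: Eu(fod)3, bound between the C4 carbonyl oxygen and O5, triggers the aromatic Claisen shift of the O5 prenyl group to C6 (dienone 10), and the crowded 1,1-dimethylallyl group then moves on by a Cope shift to C8, the carbon para to O5, before enolisation gives phenol 11; this para-Claisen-Cope sequence is known for 5-O-prenylflavanones and for 2-prenyloxy-4,6-dialkoxyacetophenones. On further heating the 1,1-dimethylpropargyl ether on O4' undergoes the propargyl Claisen rearrangement to C5' and enolises to allenylphenol 12, and a 1,5-hydrogen shift from the O4' hydroxyl to the central allene carbon gives the Z o-quinone methide 13, which is the classical thermal route to 2,2-dimethylchromenes. Ring D is closed from 13 by a thermally allowed disrotatory oxa-6π electrocyclisation that forms the O4'-CMe2 bond and restores the aromaticity of ring B, which makes the cascade irreversible. No new stereocentre remains (the C6 centre of 10 is erased on the way to 11 and ring D has none), and C2 is a spectator that should hold because the medium contains neither base nor a 4'-phenoxide, the two triggers of ring C opening. Site selectivity in ring A rests on the blocked ortho carbon C4a, on the O7 MOM ether, which offers no proton for early enolisation of 10, and on the strain of the quaternary group between two oxygenated carbons, while in ring B it rests on the prenyl group at C3', which leaves C5' as the only ortho carbon where the first shift can be followed by enolisation. The two cascades run in separate rings and share only heat, so neither should disturb the other, and the isomerisation consumes no reagent.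

Step 9
Reactants: 14 (2S)-7-O-(methoxymethyl)maackiaflavanone B
Product: 15 maackiaflavanone B
Conditions: HCl (dilute), MeOH, 40 °C
Reagents that add atoms: none
Why: Acid-catalysed acetal exchange (MOM cleavage), the usual last step in syntheses of prenylated flavanones, under which dilute acid at mild temperature should spare the two prenyl groups and the ring D alkene and should not touch C2, since acid generates neither the enolate nor the phenoxide needed to open ring C.

**Compound list**

1 | 2,4,6-trihydroxyacetophenone | CC(=O)c1c(O)cc(O)cc1O | starting material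
2 | 2,6-dihydroxy-4-(methoxymethoxy)acetophenone | CC(=O)c1c(O)cc(OCOC)cc1O | intermediate
3 | 2-hydroxy-4-(methoxymethoxy)-6-(prenyloxy)acetophenone | CC(=O)c1c(O)cc(OCOC)cc1OCC=C(C)C | intermediate
4 | 4-hydroxybenzaldehyde | O=Cc1ccc(O)cc1 | starting material
5 | 4-hydroxy-3-prenylbenzaldehyde | O=Cc1ccc(O)c(CC=C(C)C)c1 | intermediate
6 | 3-prenyl-4-(2-methylbut-3-yn-2-yloxy)benzaldehyde | O=Cc1ccc(OC(C)(C)C#C)c(CC=C(C)C)c1 | intermediate
7 | (E)-2'-hydroxy-4'-(methoxymethoxy)-6'-(prenyloxy)-3-prenyl-4-(2-methylbut-3-yn-2-yloxy)chalcone | O=C(/C=C/c1ccc(OC(C)(C)C#C)c(CC=C(C)C)c1)c1c(O)cc(OCOC)cc1OCC=C(C)C | intermediate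
8 | (±)-7-(methoxymethoxy)-5-(prenyloxy)-2-[3-prenyl-4-(2-methylbut-3-yn-2-yloxy)phenyl]chroman-4-one (racemic at C2) | O=C1CC(c2ccc(OC(C)(C)C#C)c(CC=C(C)C)c2)Oc2cc(OCOC)cc(OCC=C(C)C)c21 | intermediate
9 | (2S)-7-(methoxymethoxy)-5-(prenyloxy)-2-[3-prenyl-4-(2-methylbut-3-yn-2-yloxy)phenyl]chroman-4-one | CC(C)=CCc1cc([C@@H]2CC(=O)c3c(OCC=C(C)C)cc(OCOC)cc3O2)ccc1OC(C)(C)C#C | intermediate
10 | C6 dienone: ring A as a cyclohexa-2,4-dienone with C5=O and a 1,1-dimethylallyl group and H on sp3 C6 (both C6 epimers, 2S), not isolated | CC(C)=CCc1cc([C@@H]2CC(=O)C3=C(O2)C=C(OCOC)C(C(C)(C)C=C)C3=O)ccc1OC(C)(C)C#C | intermediate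
11 | 8-prenyl phenol: (2S)-5-hydroxy-7-(methoxymethoxy)-8-prenyl-2-[3-prenyl-4-(2-methylbut-3-yn-2-yloxy)phenyl]chroman-4-one, not isolated | CC(C)=CCc1cc([C@@H]2CC(=O)c3c(O)cc(OCOC)c(CC=C(C)C)c3O2)ccc1OC(C)(C)C#C | intermediate
12 | allenylphenol: (2S)-5-hydroxy-2-[4-hydroxy-3-(3-methylbuta-1,2-dienyl)-5-prenylphenyl]-7-(methoxymethoxy)-8-prenylchroman-4-one, not isolated | CC(C)=CCc1cc([C@@H]2CC(=O)c3c(O)cc(OCOC)c(CC=C(C)C)c3O2)cc(C=C=C(C)C)c1O | intermediate
13 | o-quinone methide: ring B as a cyclohexa-2,4-dienone with C4'=O and a Z exocyclic C5'=CH-CH=CMe2 unit (2S), not isolated | CC(C)=CCC1=CC([C@@H]2CC(=O)c3c(O)cc(OCOC)c(CC=C(C)C)c3O2)=C/C(=C/C=C(C)C)C1=O | intermediate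
14 | (2S)-7-O-(methoxymethyl)maackiaflavanone B | CC(C)=CCc1cc([C@@H]2CC(=O)c3c(O)cc(OCOC)c(CC=C(C)C)c3O2)cc2c1OC(C)(C)C=C2 | intermediate
15 | maackiaflavanone B, (2S)-5,7-dihydroxy-2-(2,2-dimethyl-8-prenyl-2H-chromen-6-yl)-8-prenylchroman-4-one | CC(C)=CCc1cc([C@@H]2CC(=O)c3c(O)cc(O)c(CC=C(C)C)c3O2)cc2c1OC(C)(C)C=C2 | target

**Step count and risks**

Total step count: 9. Longest linear sequence: 7 steps (steps 1, 2, 5, 6, 7, 8, 9; the branch through steps 3 and 4 is equally long).

**Step 8 (key step).**
- Risk: enolisation straight after the first shift could arrest the C5 unit at C6 in its reversed form. Prolonged heating could also open ring C by a retro-oxa-Michael process and erode the configuration at C2.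
- Fallback: the two migrations are separated, and ring D is closed by π-acid catalysis in place of heat. Setting out from 9, Eu(fod)3 in CHCl3 at 60 °C should carry out only the ring A para-Claisen-Cope rearrangement and allow 8-prenyl phenol 11 to be isolated. Catalytic Ph3PAuNTf2 in CH2Cl2 at room temperature should then activate the alkyne for a 6-endo-dig hydroarylation by C5', which closes ring D and comes back to the route at 14. No compound outside the compound list is made on this way (F0).

**Step 7.**
- Risk: slow hydride transfer to the electron-rich carbonyl group flanked by the O5 ether, or binding of the terminal alkyne to rhodium, could shrink the rate difference between the two enantiomers.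
- Fallback: resolution by an enzyme at the alcohol oxidation level. Setting out from 8, NaBH4 in MeOH/THF at 0 °C should give the racemic 2,4-cis-flavan-4-ol F1. A lipase (Burkholderia cepacia lipase or Candida antarctica lipase B) with vinyl acetate in MTBE should, following the Kazlauskas rule, leave the (2S,4S)-flavan-4-ol F2 and turn its enantiomer into the (2R,4R)-flavan-4-yl acetate F3. After chromatography, Dess-Martin periodinane with NaHCO3 in CH2Cl2 should oxidise F2 and come back to the route at 9.

**Step 9.**
- Risk: acid-catalysed addition of the freed O7 hydroxyl to the C8 prenyl double bond, or addition of methanol to the ring D double bond, could compete with acetal cleavage.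
- Fallback: exchange of the acetal for a silyl ether without Brønsted acid, then removal by fluoride. Setting out from 14, TESOTf and 2,2'-bipyridyl in CH2Cl2 at 0 °C should convert the aryl MOM ether directly into the 7-O-triethylsilyl ether F4. Any silylation of the chelated 5-OH would be undone in the next operation. Et3N·3HF in THF at 0 °C should then free the phenol and come back to the route at 15.

**Further compounds**

F0 | step 8 | none | none
F1 | step 7 | (±)-2,4-cis-7-(methoxymethoxy)-5-(prenyloxy)-2-[3-prenyl-4-(2-methylbut-3-yn-2-yloxy)phenyl]chroman-4-ol (racemate, both enantiomers written) | CC(C)=CCc1cc([C@@H]2C[C@H](O)c3c(OCC=C(C)C)cc(OCOC)cc3O2)ccc1OC(C)(C)C#C.CC(C)=CCc1cc([C@H]2C[C@@H](O)c3c(OCC=C(C)C)cc(OCOC)cc3O2)ccc1OC(C)(C)C#C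
F2 | step 7 | (2S,4S)-7-(methoxymethoxy)-5-(prenyloxy)-2-[3-prenyl-4-(2-methylbut-3-yn-2-yloxy)phenyl]chroman-4-ol | CC(C)=CCc1cc([C@@H]2C[C@H](O)c3c(OCC=C(C)C)cc(OCOC)cc3O2)ccc1OC(C)(C)C#C
F3 | step 7 | (2R,4R)-7-(methoxymethoxy)-5-(prenyloxy)-2-[3-prenyl-4-(2-methylbut-3-yn-2-yloxy)phenyl]chroman-4-yl acetate | CC(C)=CCc1cc([C@H]2C[C@@H](OC(C)=O)c3c(OCC=C(C)C)cc(OCOC)cc3O2)ccc1OC(C)(C)C#C
F4 | step 9 | (2S)-7-O-(triethylsilyl)maackiaflavanone B | CC(C)=CCc1cc([C@@H]2CC(=O)c3c(O)cc(O[Si](CC)(CC)CC)c(CC=C(C)C)c3O2)cc2c1OC(C)(C)C=C2
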